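Retrosynthesis: the four phenols are masked as methyl ethers and a removable chlorine is placed on each C5. Both pyranone (C) rings are then opened by cutting O1–C8a and C4–C4a, followed by both C2–C3 bonds and finally the central C3'–C3''' biaryl bond.
Enabling feature: in each isoflavone half, O1 and C4 are attached to the neighbouring A-ring carbons C8a and C4a. Ring A is therefore an aryne synthon, and O1–C2=C3–C4 is the enolate oxygen, alkene and ester carbon of a methyl 2-aryl-3-hydroxyacrylate.
Forward: methyl 4-methoxyphenylacetate is brominated and homocoupled, which joins both B rings, and both side chains are formylated with methyl formate. Two molecules of 3-chloro-5-methoxybenzyne then bring in both A rings and close both C rings in one flask.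
The aryne comes from 2-chloro-4-methoxy-6-(trimethylsilyl)phenyl triflate, made in three steps from 2-chloro-4-methoxyphenol. That phenol has a single free ortho position, so silicon can be placed without regiochemical doubt, and the chlorine steers the enolate oxygen to C8a.
End game: homogeneous palladium-catalysed hydrodechlorination, then fourfold O-demethylation.
Stereochemistry: there is none to set; only the Z geometry of the enolate matters, because ring closure depends on it.
Key step: step 7

Assumption: the SMILES carries no stereodescriptor, and a biaryl axis flanked by only two ortho hydroxyl groups is not configurationally stable. The target is therefore treated as achiral and no enantioselective step is needed.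

Step 1
Reactants: 1 methyl 2-(4-methoxyphenyl)acetate
Product: 2 methyl 2-(3-bromo-4-methoxyphenyl)acetate
Conditions: NBS (1.05 equiv), MeCN, 0 °C → rt
Reagents that add atoms: N-bromosuccinimide, O=C1CCC(=O)N1Br
Why: In this electrophilic aromatic bromination the methoxy group directs to its free ortho position because the para position carries the side chain, and NBS in acetonitrile reacts ionically, so the benzylic CH2 is left alone.

Step 2
Reactants: 2 methyl 2-(3-bromo-4-methoxyphenyl)acetate (two molecules)
Product: 3 dimethyl 2,2'-(6,6'-dimethoxy[1,1'-biphenyl]-3,3'-diyl)diacetate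
Conditions: NiCl2(PPh3)2 (10 mol %), Zn dust, Et4NI, THF, 50 °C
Reagents that add atoms: none
Why: Nickel(0)-catalysed reductive Ullmann-type homocoupling with zinc as terminal reductant runs under neutral conditions, tolerates methyl esters and one ortho-methoxy group per ring, and makes the C3'–C3''' bond symmetrically.

Step 3
Reactants: 3 dimethyl 2,2'-(6,6'-dimethoxy[1,1'-biphenyl]-3,3'-diyl)diacetate; 4 methyl formate (excess)
Product: 5 dimethyl (2Z,2'Z)-2,2'-(6,6'-dimethoxy[1,1'-biphenyl]-3,3'-diyl)bis(3-hydroxyprop-2-enoate)
Conditions: NaH, THF, 0 °C → rt; then cold 1 M HCl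
Reagents that add atoms: none
Why: This crossed Claisen condensation (α-formylation) of an arylacetate with a non-enolisable formate is driven by formation of the stabilised enolate, and acidification should give the hydrogen-bonded Z enol in equilibrium with its aldehyde tautomer.

Step 4
Reactants: 6 2-chloro-4-methoxyphenol
Product: 7 2-bromo-6-chloro-4-methoxyphenol
Conditions: NBS (1.0 equiv), i-Pr2NH (10 mol %), CH2Cl2, 0 °C → rt
Reagents that add atoms: N-bromosuccinimide, O=C1CCC(=O)N1Br
Why: In this amine-catalysed ortho-bromination of a phenol the hydroxyl group is the dominant director, and with its para and one ortho position occupied, bromine should enter at C6.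

Step 5
Reactants: 7 2-bromo-6-chloro-4-methoxyphenol
Product: 8 (2-bromo-6-chloro-4-methoxyphenoxy)trimethylsilane
Conditions: (Me3Si)2NH, THF, 70 °C; volatiles removed in vacuo
Reagents that add atoms: hexamethyldisilazane, C[Si](C)(C)N[Si](C)(C)C
Why: O-Silylation of a phenol with hexamethyldisilazane releases only a volatile by-product, so the moisture-sensitive ether can be carried on without chromatography.

Step 6
Reactants: 8 (2-bromo-6-chloro-4-methoxyphenoxy)trimethylsilane
Product: 11 2-chloro-4-methoxy-6-(trimethylsilyl)phenyl trifluoromethanesulfonate, via aryllithium 9 (not isolated), via lithium phenoxide 10 (not isolated)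
Conditions: n-BuLi (1.1 equiv), THF, −78 °C; then Tf2O (1.2 equiv), −78 °C → 0 °C
Reagents that add atoms: trifluoromethanesulfonic anhydride, O=S(=O)(OS(=O)(=O)C(F)(F)F)C(F)(F)F
Why: Bromine–lithium exchange, which is much faster than any reaction at C–Cl, gives an ortho-lithiated aryl silyl ether that undergoes the 1,3 O→C silyl shift (retro-Brook rearrangement), and triflation of the released phenoxide is the standard entry to o-silylaryl triflates.

Step 7
Reactants: 5 dimethyl (2Z,2'Z)-2,2'-(6,6'-dimethoxy[1,1'-biphenyl]-3,3'-diyl)bis(3-hydroxyprop-2-enoate); 11 2-chloro-4-methoxy-6-(trimethylsilyl)phenyl trifluoromethanesulfonate (two molecules incorporated, three equivalents used)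
Product: 14 3,3'-(6,6'-dimethoxy[1,1'-biphenyl]-3,3'-diyl)bis(5-chloro-7-methoxy-4H-chromen-4-one), via 3-chloro-5-methoxybenzyne 12 (not isolated), via mono-annulated hydroxyacrylate 13 (not isolated)
Conditions: 11 (3 equiv), CsF (10 equiv), THF, 65 °C
Reagents that add atoms: none
Why: Proposed new method: fluoride desilylates 11 and loss of triflate gives aryne 12, the caesium enolate oxygen of 5 adds to its C8a terminus, and the C4a aryl anion thus formed attacks the adjacent methyl ester and expels methoxide, so that O1–C8a and C4–C4a arise in one event, first to give 13 and then again to give 14. The closest known reaction type is the CsF-mediated annulation of arynes with methyl salicylates to xanthones, of which the hydroxyacrylate is the open-chain vinylogous counterpart, and the use of an acyclic α-formyl ester enolate is the new element. Each pyranone closes by a 6-exo-trig acyl substitution and no stereocentre is created. The step needs oxygen at C8a rather than C4a, and this rests on the C5 chlorine, whose inductive pull distorts the aryne and places the developing negative charge next to itself, outweighing the small opposite bias of the C7 methoxy group. O-Arylation rather than C-arylation is expected because α-aryl-α-formyl ester enolates are alkylated on oxygen even by soft electrophiles such as methyl iodide, whereas attack through carbon would have to assemble a fully substituted diaryl carbon. Closure also needs the new aryloxy group cis to the ester, which THF without crown ether should favour by keeping the enolate as a cation-bridged, U-shaped contact ion pair.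

Step 8
Reactants: 14 3,3'-(6,6'-dimethoxy[1,1'-biphenyl]-3,3'-diyl)bis(5-chloro-7-methoxy-4H-chromen-4-one)
Product: 15 3,3'-(6,6'-dimethoxy[1,1'-biphenyl]-3,3'-diyl)bis(7-methoxy-4H-chromen-4-one)
Conditions: Pd(OAc)2 (10 mol %), (2-biphenylyl)P(t-Bu)2 (20 mol %), HCO2Na (6 equiv), 1,4-dioxane–MeOH, 80 °C
Reagents that add atoms: none
Why: Homogeneous palladium-catalysed hydrodechlorination (oxidative addition into the carbonyl-activated C5–Cl bond, formate exchange, decarboxylation to Ar–Pd–H, reductive elimination) is chosen over Pd/C because heterogeneous transfer hydrogenation is known to saturate the C2=C3 bond of isoflavones.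

Step 9
Reactants: 15 3,3'-(6,6'-dimethoxy[1,1'-biphenyl]-3,3'-diyl)bis(7-methoxy-4H-chromen-4-one)
Product: 16 3,3'-(6,6'-dihydroxy[1,1'-biphenyl]-3,3'-diyl)bis(7-hydroxy-4H-chromen-4-one) (target, CNP0386002.0)
Conditions: BBr3 (12 equiv), CH2Cl2, −78 °C → rt; then ice–water
Reagents that add atoms: none
Why: Lewis acid-mediated cleavage of aryl methyl ethers with boron tribromide is the standard deprotection of methylated isoflavones, and the chromone rings and the biaryl bond are inert to it.

Compound list
1 | methyl 2-(4-methoxyphenyl)acetate | COC(=O)Cc1ccc(OC)cc1 | starting material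
2 | methyl 2-(3-bromo-4-methoxyphenyl)acetate | COC(=O)Cc1ccc(OC)c(Br)c1 | intermediate
3 | dimethyl 2,2'-(6,6'-dimethoxy[1,1'-biphenyl]-3,3'-diyl)diacetate | COC(=O)Cc1ccc(OC)c(-c2cc(CC(=O)OC)ccc2OC)c1 | intermediate
4 | methyl formate | COC=O | starting material
5 | dimethyl (2Z,2'Z)-2,2'-(6,6'-dimethoxy[1,1'-biphenyl]-3,3'-diyl)bis(3-hydroxyprop-2-enoate) | O/C=C(/c1ccc(OC)c(-c2cc(/C(=C/O)C(=O)OC)ccc2OC)c1)C(=O)OC | intermediate
6 | 2-chloro-4-methoxyphenol | COc1ccc(O)c(Cl)c1 | starting material
7 | 2-bromo-6-chloro-4-methoxyphenol | COc1cc(Cl)c(O)c(Br)c1 | intermediate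
8 | (2-bromo-6-chloro-4-methoxyphenoxy)trimethylsilane | COc1cc(Cl)c(O[Si](C)(C)C)c(Br)c1 | intermediate
9 | [3-chloro-5-methoxy-2-(trimethylsilyloxy)phenyl]lithium (formed in situ) | COc1cc(Cl)c(O[Si](C)(C)C)c([Li])c1 | intermediate
10 | lithium 2-chloro-4-methoxy-6-(trimethylsilyl)phenoxide (formed in situ) | COc1cc(Cl)c([O-])c([Si](C)(C)C)c1.[Li+] | intermediate
11 | 2-chloro-4-methoxy-6-(trimethylsilyl)phenyl trifluoromethanesulfonate | COc1cc(Cl)c(OS(=O)(=O)C(F)(F)F)c([Si](C)(C)C)c1 | intermediate
12 | 3-chloro-5-methoxybenzyne (formed in situ) | COC1=CC#CC(Cl)=C1 | intermediate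
13 | methyl (Z)-2-[3'-(5-chloro-7-methoxy-4-oxo-4H-chromen-3-yl)-6,6'-dimethoxy[1,1'-biphenyl]-3-yl]-3-hydroxyprop-2-enoate (formed in situ) | O=c1c(-c2ccc(OC)c(-c3cc(/C(=C/O)C(=O)OC)ccc3OC)c2)coc2cc(OC)cc(Cl)c12 | intermediate
14 | 3,3'-(6,6'-dimethoxy[1,1'-biphenyl]-3,3'-diyl)bis(5-chloro-7-methoxy-4H-chromen-4-one) | O=c1c(-c2ccc(OC)c(-c3cc(-c4coc5cc(OC)cc(Cl)c5c4=O)ccc3OC)c2)coc2cc(OC)cc(Cl)c12 | intermediate
15 | 3,3'-(6,6'-dimethoxy[1,1'-biphenyl]-3,3'-diyl)bis(7-methoxy-4H-chromen-4-one) | O=c1c(-c2ccc(OC)c(-c3cc(-c4coc5cc(OC)ccc5c4=O)ccc3OC)c2)coc2cc(OC)ccc12 | intermediate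
16 | 3,3'-(6,6'-dihydroxy[1,1'-biphenyl]-3,3'-diyl)bis(7-hydroxy-4H-chromen-4-one) | O=c1c(-c2ccc(O)c(-c3cc(-c4coc5cc(O)ccc5c4=O)ccc3O)c2)coc2cc(O)ccc12 | target

Total step count: 9. Longest linear sequence: 6 steps (steps 1–3 or steps 4–6, followed by steps 7–9).

Steps most likely to fail

First, step 7, the new method. Four processes could defeat it:
- The enolate may be arylated at carbon. The aryl anion would then add to the formyl group and the strained alkoxide would fragment, a formal insertion of the aryne into the C–CHO bond.
- Arylation may occur from the extended enolate rather than the cation-bridged one. The aryl anion is then trans to the ester and is only protonated.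
- The ortho-chloroaryl anion may lose chloride before it reaches the ester.
- Both ends of the molecule have to react.

The fallback is the classical deoxybenzoin construction, which needs neither aryne nor chlorine. It sets out from 3 and comes back to the route at 16. Saponification (LiOH, THF–H2O) would give 2,2'-(6,6'-dimethoxy[1,1'-biphenyl]-3,3'-diyl)diacetic acid F1. Friedel–Crafts acylation of resorcinol in BF3·OEt2 at 85 °C would give the bis(deoxybenzoin) 2,2'-(6,6'-dimethoxy[1,1'-biphenyl]-3,3'-diyl)bis[1-(2,4-dihydroxyphenyl)ethan-1-one] F2. Vilsmeier-type one-carbon cyclisation (DMF, BF3·OEt2, MsCl, 50–70 °C) would give 3,3'-(6,6'-dimethoxy[1,1'-biphenyl]-3,3'-diyl)bis(7-hydroxy-4H-chromen-4-one) F3. The BBr3 conditions of step 9 would then convert F3 into 16.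

Second, step 8. Oxidative addition into the C–Cl bonds, which are crowded by the peri carbonyl, may stall after one site. Alternatively, the palladium hydride may begin conjugate reduction of C2=C3. The fallback accepts over-reduction and corrects it afterwards. It sets out from 14 and comes back at 15. Hydrogenation over Pd/C (H2, NaOAc, THF–MeOH) would remove both chlorines and deliberately saturate both enone double bonds. This gives 3,3'-(6,6'-dimethoxy[1,1'-biphenyl]-3,3'-diyl)bis(7-methoxychroman-4-one) F4 as a mixture of C3 epimers. Dehydrogenation with DDQ in refluxing 1,4-dioxane would restore both chromones.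

Third, step 2. Hydrodebromination of the aryl–nickel species, or slow coupling next to the ortho-methoxy groups, may erode the homocoupling. The fallback replaces the reductive dimerisation by a two-stage cross-coupling. It sets out from 2 and comes back at 3. Miyaura borylation (B2pin2, PdCl2(dppf), KOAc, dioxane, 85 °C) would give methyl 2-[4-methoxy-3-(4,4,5,5-tetramethyl-1,3,2-dioxaborolan-2-yl)phenyl]acetate F5. Suzuki–Miyaura coupling of F5 with a second portion of 2 (Pd(OAc)2, SPhos, K3PO4, toluene–H2O, 80 °C) would then form the biaryl bond.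

Further compounds
F1 | step 7 | 2,2'-(6,6'-dimethoxy[1,1'-biphenyl]-3,3'-diyl)diacetic acid | OC(=O)Cc1ccc(OC)c(-c2cc(CC(=O)O)ccc2OC)c1
F2 | step 7 | 2,2'-(6,6'-dimethoxy[1,1'-biphenyl]-3,3'-diyl)bis[1-(2,4-dihydroxyphenyl)ethan-1-one] | O=C(Cc1ccc(OC)c(-c2cc(CC(=O)c3ccc(O)cc3O)ccc2OC)c1)c1ccc(O)cc1O
F3 | step 7 | 3,3'-(6,6'-dimethoxy[1,1'-biphenyl]-3,3'-diyl)bis(7-hydroxy-4H-chromen-4-one) | O=c1c(-c2ccc(OC)c(-c3cc(-c4coc5cc(O)ccc5c4=O)ccc3OC)c2)coc2cc(O)ccc12
F4 | step 8 | 3,3'-(6,6'-dimethoxy[1,1'-biphenyl]-3,3'-diyl)bis(7-methoxychroman-4-one), mixture of C3 epimers | O=C1c2ccc(OC)cc2OCC1c1ccc(OC)c(-c2cc(C3COc4cc(OC)ccc4C3=O)ccc2OC)c1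
F5 | step 2 | methyl 2-[4-methoxy-3-(4,4,5,5-tetramethyl-1,3,2-dioxaborolan-2-yl)phenyl]acetate | COC(=O)Cc1ccc(OC)c(B2OC(C)(C)C(C)(C)O2)c1
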